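(All constants were chosen freely.)

Four neighbouring flasks share one charge of reagent and differ in the charge of starting material, which passes the reagent at the east flask.

    starting material + reagent → intermediate A (k1 = 70 M⁻¹ min⁻¹)
    starting material ⇌ intermediate B (K2 = 2.0, k2 = 0.31 min⁻¹)
    reagent + intermediate B → target (k3 = 0.17 M⁻¹ min⁻¹)
    reagent + intermediate A ⇌ intermediate C (K4 = 32 M⁻¹, k4 = 0.52 M⁻¹ min⁻¹)
    starting material → decomposition product (k5 = 1.9 × 10⁻⁵ min⁻¹)
    2 starting material → self-condensation product (k6 = 0.17 M⁻¹ min⁻¹)
    capture agent + intermediate A → trapped intermediate (k7 = 4.0 M⁻¹ min⁻¹)

in all of them: reagent 11.5 mM; capture agent 0.220 mM; time 6.0 h
- west: starting material 1.2 mM
- north: starting material 4.0 mM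
- east: starting material 12 mM
- south-west: starting material 30 mM

- [target] at the end for west, north, east, south-west, in this order
- how that number moves from the first to the last of them (falls, then rises / rises, then falls / hardly changes / rises all the way / falls all the way)

- percentages count the starting material that a species holds: one self-condensation product counts as two
- a doubled species enters its step squared and goes two at a time
- "hardly changes" means that all values lie within two and a half points (for a concentration: within two and a half percent of the largest)
- run time (west): 6.0 h
- a step back or a flat step of under half a percent of the largest counts as no turn

We follow one molecule of starting material through the west flask. In the first instants it stands at a fork. Reagent takes it to intermediate A with a half-life of 0.86 min, and at the start that rate is 2.6 times the forward rate to intermediate B. A molecule that does step into intermediate B returns at 0.155 min⁻¹ and is caught by reagent at 0.001955 min⁻¹, so nearly all visits end back in starting material. The molecule therefore comes to the fork again and again. Each pass through the fork offers an exit to intermediate A and an exit to target, and both exits scale with reagent, so reagent cancels from their ratio while the catch stays far below the return. What remains is the equilibrium constant of the step to intermediate B times the rate constant of the step to target, over the rate constant of the step to intermediate A. We call this selectivity factor the leak, 0.486%: the fraction of the starting material that ends as target when reagent outlasts the pool of starting material and intermediate B.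

In the first minutes of the west run the pool drains, and decomposition, with a half-life of 25 d, is far too slow to compete. With the concentrations as charged, intermediate A in the west flask meets capture agent with a half-life of 13 h and binds reagent at an equilibrium constant times reagent of 0.37; both act on molecules already past the fork.

So we commit to 0.00583 mM for west and 0.0194 mM for north. The pool relaxes with a half-life of 1.49 min, but against starting material as charged, reagent has a half-life of 0.825 min in the east flask and 0.330 min in the south-west flask. Intermediate B is thus still filling as reagent falls away. For east we expect less than 0.0559 mM, the leak on the reagent charge. For south-west, letting intermediate B fill linearly while reagent dies, we get about 0.00412 mM. Our row rises, then falls.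

The forecast reads 0.0057 mM, 0.019 mM, 0.034 mM, 0.008 mM, and rises, then falls, on the ground that “the starting material outruns the reagent, which is used up before much intermediate B has built up”. At south-west it stands at twice our figure.

The flasks give 0.00553 mM, 0.0168 mM, 0.0333 mM, 0.00816 mM: rises, then falls, with the turn at a charge of 11 mM. In the west flask target holds 0.461% of the charge, against a leak of 0.486%, with 87.3% of the reagent still there. In the north flask the same leak stands against 0.420% of the charge, with 59.4% of the reagent left.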